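Percent of the substrate charged is the unit of the questions below, and one division tells how far that percentage can climb.

| setting | Thursday's | Wednesday's | dusk | summer | spring | noon |
|---|---|---|---|---|---|---|
| substrate | 0.34 M | 0.75 M | 0.50 M | 0.50 M | 0.50 M | 0.50 M |
| partner | 0.525 M | 0.525 M | 0.525 M | 0.525 M | 0.525 M | 0.525 M |
| temperature | 55 °C | 88 °C | 40 °C |  | 70 °C | 100 °C |
| remark | run made earlier | run made earlier |  | at 40 °C until 50 s, from then on at 100 °C |  |  |
| time |  |  | 2.5 min | 2.5 min | 2.5 min | 2.5 min |

| run | time / s | target / % |
|---|---|---|
| Thursday's | 10.0 | 36.5 |
| Thursday's | 12.0 | 41.9 |
| Thursday's | 20.0 | 56.3 |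
| Thursday's | 25.0 | 61.3 |
| Thursday's | 30.0 | 66.0 |
| Thursday's | 40.0 | 73.4 |
| Wednesday's | 10.0 | 62.7 |

(scatter of a reading: 0.3 percentage points)

- what is said of target includes crystals
- crystals is a solid; its amount is given per volume of the solution
- on the list of suspects stand: substrate <-> other conformer; substrate + partner -> target; partner + other conformer -> isomer of the product; crystals <-> target
- in a conversion other conformer counts as not yet reacted

- which flask leads in amount of target, in percent of the substrate charged ("all alike" within 1.5 percentage points) (dusk / summer / spring / noon / all alike)
- how much target is there at the end, in percent of the substrate charged: dusk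
- how much target is there at the end, in percent of the substrate charged: summer
- how much target is there at the end, in percent of the substrate charged: spring
- how much target is there at the end, in percent of the substrate charged: noon

Divide the rate at which target forms by the rate at which partner goes into it: the answer is one, and time drops out. For the four flasks that leaves 1.05. This number, the partner allowance, partner charged divided by substrate charged, is a ceiling on target as a fraction of the substrate charge; the whole charge is the other ceiling.

Ines and Tom read the runs differently. Ines holds that there is one step and that all reacted substrate becomes target. The allowance stands above one, so substrate is the limiting reagent and the whole charge is her ceiling. She expects noon, at 100 °C, to come nearest to it. At 10.0 s, Wednesday's run at 88 °C reads 62.7 % and Thursday's run at 55 °C reads 36.5 %, though their charges differ. Wednesday's allowance is 0.700, and its reading stands 7.3 percentage points below that; Ines takes the gap for reaction still to come.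

Tom holds that some partner leaks to the isomer of the product, and that the same gap may be that leak. His forecast names summer as the leader, with dusk 74 %, summer 94 %, spring 92.5 % and noon 92 %. His ground is “Selectivity probably falls slightly with temperature, though this is poorly fixed”. Ines's fit of one step, first order in substrate and in partner, with all reacted substrate read as target, gives dusk 76.6 %.

The flasks end with noon in the lead at 99.5 %, ahead of spring at 94.8 % and summer at 91.9 %, so Ines has the leader. Tom's leak is real in the cold: at 2.50 min, dusk holds 11.8 % of isomer of the product and noon 0.390 %, and dusk's target, 65.7 %, stands below both the forecast and Ines's fit. The allowance of 1.05 leaves 4.76 % of the partner's own charge over once the substrate is used, and noon ends with 4.9 % of its partner.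

    substrate ⇌ other conformer (K = 0.520, k = 0.0780 s⁻¹, Ea = 82.0 kJ mol⁻¹, ΔH = −80.0 kJ mol⁻¹)
    substrate + partner → target (k = 0.0510 L mol⁻¹ s⁻¹, Ea = 48.0 kJ mol⁻¹)
    partner + other conformer → isomer of the product (k = 0.0200 L mol⁻¹ s⁻¹, Ea = 64.0 kJ mol⁻¹)
    crystals ⇌ target, rate k4*(cs4 - [target]) while solid is left; crystals form when [target] > cs4 (solubility = 0.290 M, k = 2.70 s⁻¹)
    (constants at 40 °C)

A neighbour of noon charged with 0.32 M of partner has an allowance of 0.640, below one, so its target should stop there. It ends with 63.8 % of target, 0 % of its partner and 36 % of the substrate.

All runs come from a simulation with constants of no real substance, noise included.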